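Ring B is disconnected at C7–C8 and C9–C10 into the diene C7=C6–C5=C10 of a ring A dienol and an E-alkene C8=C9. The key step is a Diels–Alder reaction templated by a temporary phenylboronate; it exploits the 1,3-relationship across C10 between the C1 oxygen of ring A and the ring C methylene C11 by tying the C1 oxygen to an oxygen on C11 of the dienophile. One operation forms both bonds and sets the quaternary C10 and the trans-disposed C8 and C9 from the C1 carbinol centre. The precursor is the mixed boronate of (S)-2,4,4-trimethyl-3-vinylcyclohex-2-en-1-ol and methyl (E)-4-hydroxybut-2-enoate. Ring C, ring B oxygenation and the spiro epoxy lactone follow.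

Key step: step 4

Remark (numbering, used throughout): ring A = C1 (CH–OAc), C2, C3, C4 (CMe2), C5 (C–OH), C10 (C–Me); ring B = C5, C6, C7 (CH–OAc), C8, C9, C10; ring C = C8, C9, C11 (CH2), C13 (spiro), C14 (CH–CO2Me, ester carbon C17); lactone = C13, C12 (C=O), O, C16, C15, with the epoxide on C15–C16; β is the face of the C10 methyl, α the opposite face.

Remark (assumption): in step 7 the (S,S) diamide-bisphosphine ligand is assumed to deliver allyl to the β face of the enolate; should the first run show the opposite sense, its (R,R) antipode is used.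

Step 1
Reactants: 1 3-ethoxy-2-methylcyclohex-2-en-1-one
Product: 3 3-ethoxy-2,6,6-trimethylcyclohex-2-en-1-one, via monomethyl enone 2 (not isolated)
Conditions: LiN(i-Pr)2 (commercial solution), THF, −78 °C; MeI, −78 → 0 °C; second charge of LiN(i-Pr)2 then MeI in the same flask
Reagents that add atoms: iodomethane, CI
Why: Kinetic deprotonation of the vinylogous ester at the alpha-prime CH2 and two successive enolate methylations should install the gem-dimethyl group (enolate alkylation); no stereocenter remains.

Step 2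
Reactants: 3 3-ethoxy-2,6,6-trimethylcyclohex-2-en-1-one
Product: 5 2,4,4-trimethyl-3-vinylcyclohex-2-en-1-one, via vinyl carbinol 4 (not isolated)
Conditions: CH2=CHMgBr, THF, 0 °C; then 1 M HCl, 23 °C
Reagents that add atoms: vinylmagnesium bromide, C=C[Mg]Br
Why: 1,2-Addition to the ketone followed by acid hydrolysis of the enol ether with loss of water transposes the enone (Stork–Danheiser sequence) and should give the cross-conjugated dienone; no stereocenter is formed.

Step 3
Reactants: 5 2,4,4-trimethyl-3-vinylcyclohex-2-en-1-one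
Product: 6 (S)-2,4,4-trimethyl-3-vinylcyclohex-2-en-1-ol
Conditions: (R)-2-methyl-CBS-oxazaborolidine (0.1 equiv), BH3·SMe2, THF, −20 °C; MeOH quench
Reagents that add atoms: none
Why: CBS reduction, in which the oxazaborolidine–borane complex treats the substituted alkenyl side as the large group and delivers hydride to one ketone face, should set the (S)-carbinol C1.

Step 4
Reactants: 6 (S)-2,4,4-trimethyl-3-vinylcyclohex-2-en-1-ol; 7 methyl (E)-4-hydroxybut-2-enoate
Product: 10 diol ester (ring A/B octalin: C5=C6; 1α-OH; 10β-Me; 9α-H; β-CH2OH on C9; 8β-H; α-CO2Me on C8), via mixed boronate 8 (not isolated), via boronate cycloadduct 9 (not isolated)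
Conditions: PhB(OH)2 (1.1 equiv), 4 Å molecular sieves, BHT, toluene, 110 °C then 150 °C (sealed tube); then 2,2-dimethylpropane-1,3-diol, 23 °C
Reagents that add atoms: none
Why: The dienol and the hydroxy enoate condense reversibly with PhB(OH)2 to the mixed boronate 8, which undergoes a concerted suprafacial [4+2] cycloaddition; the closest known reaction type is the phenylboronic acid-templated Diels–Alder reaction of 2,4-dienols with 4-hydroxybut-2-enoates. Ring B closes by the [4+2] itself (bonds C7–C8 and C9–C10), and the temporary seven-membered dioxaborepane closes with it as a fused ring because the tether joins the two proximal termini. C10 is set because the tether on the C1 oxygen delivers the dienophile to the diene face syn to that oxygen, so the C10 methyl ends anti to C1–O. C8 and C9 come out trans from the E geometry of the dienophile, and their sense relative to C10 follows from the transition state with the ester endo over C6–H and the tethered CH2 exo, the alternative being disfavoured because the endo position at C9 lies over C5 next to the gem-dimethyl carbon C4. The step needs regioselectivity (C9 to the hindered C10), which the tether enforces against the modest electronic preference, and ester-endo selectivity, which secondary overlap and the shape of the diene should secure. Diol exchange at boron should then free diol ester 10.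

Step 5
Reactants: 10 diol ester
Product: 11 β-keto ester diol (C8–C14(=O)–C13H2–CO2t-Bu, 11-OH, 1α-OH)
Conditions: LiN(i-Pr)2 (5 equiv), tert-butyl acetate (5 equiv), THF, −78 °C; add 10, −78 → −30 °C; aq. NH4Cl
Reagents that add atoms: tert-butyl acetate, CC(=O)OC(C)(C)C
Why: In this crossed Claisen condensation the lithium enolate of tert-butyl acetate should acylate on the C8 methyl ester (or on the lactone formed from it in situ), the product being protected as its enolate, while C8 stays in the equatorial configuration.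

Step 6
Reactants: 11 β-keto ester diol
Product: 14 tricyclic β-keto ester (ring C closed: C14 ketone; C13–CO2t-Bu; C11H2; 1α-OH; C5=C6), via keto aldehyde 12 (not isolated), via alkylidene keto ester 13 (not isolated)
Conditions: TEMPO (0.1 equiv), PhI(OAc)2 (1.1 equiv), NaHCO3, CH2Cl2, 0 → 23 °C; then L-proline (0.2 equiv), diethyl 2,6-dimethyl-1,4-dihydropyridine-3,5-dicarboxylate (1.2 equiv), 23 °C
Reagents that add atoms: none
Why: TEMPO/PhI(OAc)2 should oxidise only the primary alcohol, the aldehyde then closes ring C by intramolecular Knoevenagel condensation with the β-keto ester, and the dihydropyridine reduces the alkylidene keto ester by hydride transfer (organocatalytic reductive alkylation); C13 remains epimerisable and needs no control here.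

Step 7
Reactants: 14 tricyclic β-keto ester
Product: 15 C13-allyl β-keto ester (allyl β, CO2t-Bu α)
Conditions: allyl acetate, Pd2(dba)3·CHCl3 (2.5 mol%), (S,S)-N,N'-(cyclohexane-1,2-diyl)bis[2-(diphenylphosphino)benzamide] (7.5 mol%), N,N,N',N'-tetramethylguanidine, toluene, 0 °C
Reagents that add atoms: allyl acetate, C=CCOC(C)=O
Why: In this Tsuji–Trost asymmetric allylic alkylation the stabilised enolate attacks the ligand-bound allylpalladium complex, and the chiral ligand rather than the weakly biased substrate (its enolate faces differ only by remote groups) should select the β face and so set quaternary C13.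

Step 8
Reactants: 15 C13-allyl β-keto ester
Product: 16 aldehyde (C13–CH2–CHO)
Conditions: OsO4 (2 mol%), NaIO4, 2,6-lutidine, 1,4-dioxane/H2O, 23 °C
Reagents that add atoms: sodium periodate, [Na+].[O-]I(=O)(=O)=O
Why: Lemieux–Johnson oxidation should cleave the unhindered terminal alkene, whereas the trisubstituted C5=C6 alkene flanked by the quaternary C4 and C10 is not dihydroxylated; no stereocenter changes.

Step 9
Reactants: 16 aldehyde
Product: 17 dimethyl acetal
Conditions: HC(OMe)3, PPTS (cat.), MeOH, 23 °C
Reagents that add atoms: trimethyl orthoformate, COC(OC)OC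
Why: Acid-catalysed acetalisation should mask the aldehyde while the neopentyl ring ketone stays untouched.

Step 10
Reactants: 17 dimethyl acetal
Product: 20 enol triflate (C14(OTf)=C8; 1α-OH), via silyl ether 18 (not isolated), via silyl triflate 19 (not isolated)
Conditions: N,O-bis(trimethylsilyl)acetamide, THF, 23 °C; KN(SiMe3)2, −78 °C; PhNTf2, −78 → 0 °C; then K2CO3 (cat.), MeOH, 0 °C
Reagents that add atoms: N-phenylbis(trifluoromethanesulfonimide), O=S(=O)(N(c1ccccc1)S(=O)(=O)C(F)(F)F)C(F)(F)F
Why: After transient silylation of the C1 hydroxyl the base removes the only α-hydrogen of the ketone (at C8) and the enolate is O-sulfonylated (enol triflate formation); mild methanolysis then removes the silyl ether.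

Step 11
Reactants: 20 enol triflate
Product: 21 unsaturated diester (C14(CO2Me)=C8)
Conditions: Pd(OAc)2 (5 mol%), 1,1'-bis(diphenylphosphino)ferrocene (10 mol%), CO (1 atm), MeOH, Et3N, DMF, 60 °C
Reagents that add atoms: carbon monoxide, [C-]#[O+]; methanol, CO
Why: Palladium-catalysed methoxycarbonylation of the enol triflate (oxidative addition, CO insertion, methanolysis) should attach the ester carbon C17 to C14.

Step 12
Reactants: 21 unsaturated diester
Product: 23 saturated diester (8β-H; 14β-CO2Me; 13α-CO2t-Bu; 1α-OH), via C14 epimer 22 (not isolated)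
Conditions: Mg turnings, MeOH, 0 → 23 °C; then NaOMe (0.3 equiv), MeOH, 40 °C
Reagents that add atoms: none
Why: In this dissolving-metal conjugate reduction the radical anion should be protonated at C8 on the β face, making C14 equatorial and the B/C junction trans as in metal reductions of steroidal ring-fusion enones (the cis product would place C14 axial, syn to the C10 methyl), and methoxide then equilibrates C14 to the ester trans to C7 and cis to the C15 side chain.

Step 13
Reactants: 23 saturated diester
Product: 24 1α-acetate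
Conditions: Ac2O, DMAP, pyridine, 40 °C
Reagents that add atoms: acetic anhydride, CC(=O)OC(C)=O
Why: DMAP-catalysed acylation should esterify the hindered axial C1 alcohol, the only free hydroxyl.

Step 14
Reactants: 24 1α-acetate
Product: 25 enone (C5=C6–C7=O)
Conditions: Rh2(cap)4 (cap = caprolactamate, 1 mol%), t-BuOOH (70% in water), K2CO3, CH2Cl2, 23 °C
Reagents that add atoms: tert-butyl hydroperoxide, CC(C)(C)OO
Why: Radical allylic oxidation by tert-butylperoxyl radicals should be regioselective because C7 is the only allylic CH2 of the C5=C6 alkene (C4 and C10 are quaternary).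

Step 15
Reactants: 25 enone
Product: 26 7β-allylic alcohol
Conditions: NaBH4, CeCl3·7H2O, MeOH, −40 °C
Reagents that add atoms: none
Why: Luche 1,2-reduction with axial hydride delivery from the α face should give the equatorial 7β-alcohol, as with steroidal 5-en-7-ones.

Step 16
Reactants: 26 7β-allylic alcohol
Product: 27 1α,7β-diacetate
Conditions: Ac2O, DMAP, pyridine, 23 °C
Reagents that add atoms: acetic anhydride, CC(=O)OC(C)=O
Why: Standard acylation of the secondary allylic alcohol with retention at C7.

Step 17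
Reactants: 27 1α,7β-diacetate
Product: 29 5α-alcohol, via hydroperoxide 28 (not isolated)
Conditions: Mn(dpm)3 (dpm = dipivaloylmethanate, 10 mol%), PhSiH3, O2 (1 atm), i-PrOH/CH2Cl2, 0 °C; then PPh3
Reagents that add atoms: dioxygen, O=O
Why: Mukaiyama hydration, in which hydrogen-atom transfer to C6 gives the tertiary C5 radical that is trapped by O2 on the α face, anti to the C10 methyl and the axial C4 methyl, should give the trans-decalin hydroperoxide, reduced in the flask to the 5α-alcohol.

Step 18
Reactants: 29 5α-alcohol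
Product: 31 spiro hydroxy lactone (lactol at C16; both epimers), via aldehyde acid 30 (not isolated)
Conditions: 85% aq. H3PO4, toluene, 23 °C
Reagents that add atoms: water, O
Why: Mild aqueous acid should cleave the tert-butyl ester and the acetal, and the liberated C12 acid adds to the C16 aldehyde (ring-chain tautomerism of a γ-aldehydo acid) to give the five-membered lactol, the tertiary alcohol, acetates and methyl ester being left alone.

Step 19
Reactants: 31 spiro hydroxy lactone
Product: 33 enol lactone (C15=C16), via lactol mesylate 32 (not isolated)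
Conditions: MsCl, Et3N, CH2Cl2, −20 → 23 °C
Reagents that add atoms: none
Why: Sulfonylation of the lactol hydroxyl to the mesylate 32 and base-induced elimination of methanesulfonate across C15–C16 (as in glycal formation from lactols) should give the enol lactone, which cannot move into conjugation because C13 is quaternary, the hindered tertiary C5 alcohol not reacting.

Step 20
Reactants: 33 enol lactone
Product: 35 spirocaesalmin, via bromohydrin 34 (not isolated)
Conditions: NBS, THF/H2O (4:1), 0 °C; then Cs2CO3 (1.0 equiv), MeCN, 0 °C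
Reagents that add atoms: water, O
Why: Bromohydrin formation then epoxide closure: the bromonium ion should form on the alkene face anti to the cis C14 ester, water opens it at the acyloxy-stabilised C16 trans to bromine, and the lactol alkoxide displaces bromide with inversion at C15 (as in 1,2-anhydro sugar formation from 2-halo lactols), which places the epoxide oxygen syn to C14 as required.

Compound list
1 | 3-ethoxy-2-methylcyclohex-2-en-1-one | CCOC1=C(C)C(=O)CCC1 | starting material
2 | 3-ethoxy-2,6-dimethylcyclohex-2-en-1-one (racemic) | CCOC1=C(C)C(=O)C(C)CC1 | intermediate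
3 | 3-ethoxy-2,6,6-trimethylcyclohex-2-en-1-one | CCOC1=C(C)C(=O)C(C)(C)CC1 | intermediate
4 | 3-ethoxy-2,6,6-trimethyl-1-vinylcyclohex-2-en-1-ol (racemic, magnesium alkoxide in the flask) | CCOC1=C(C)C(O)(C=C)C(C)(C)CC1 | intermediate
5 | 2,4,4-trimethyl-3-vinylcyclohex-2-en-1-one | C=CC1=C(C)C(=O)CCC1(C)C | intermediate
6 | (S)-2,4,4-trimethyl-3-vinylcyclohex-2-en-1-ol | O[C@H]1CCC(C)(C)C(C=C)=C1C | intermediate
7 | methyl (E)-4-hydroxybut-2-enoate | COC(=O)/C=C/CO | starting material
8 | mixed phenylboronate of 6 (through O1) and 7 (through its hydroxyl) | COC(=O)/C=C/COB(c1ccccc1)O[C@H]1CCC(C)(C)C(C=C)=C1C | intermediate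
9 | boronate cycloadduct (octalin with C5=C6; 1α-O and the β-CH2O on C9 bridged by B–Ph; 8α-CO2Me; 10β-Me) | COC(=O)[C@@H]1CC=C2C(C)(C)CC[C@@H]3OB(c4ccccc4)OC[C@@H]1[C@]23C | intermediate
10 | diol ester: methyl 8-hydroxy-1-(hydroxymethyl)-5,5,8a-trimethyl-1,2,3,5,6,7,8,8a-octahydronaphthalene-2-carboxylate (1α-OH, 10β-Me, 9α-H, 8β-H, C5=C6) | COC(=O)[C@@H]1CC=C2C(C)(C)CC[C@H](O)[C@]2(C)[C@H]1CO | intermediate
11 | β-keto ester diol (C8–C(=O)–CH2–CO2t-Bu; 11-OH; 1α-OH) | CC(C)(C)OC(=O)CC(=O)[C@@H]1CC=C2C(C)(C)CC[C@H](O)[C@]2(C)[C@H]1CO | intermediate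
12 | keto aldehyde (C11 aldehyde) | CC(C)(C)OC(=O)CC(=O)[C@@H]1CC=C2C(C)(C)CC[C@H](O)[C@]2(C)[C@H]1C=O | intermediate
13 | tricyclic alkylidene keto ester (C11=C13, C14 ketone) | CC(C)(C)OC(=O)C1=C[C@H]2[C@@H](CC=C3C(C)(C)CC[C@H](O)[C@]23C)C1=O | intermediate
14 | tricyclic β-keto ester (C14 ketone, C13–CO2t-Bu, epimers at C13; 1α-OH; C5=C6) | CC(C)(C)OC(=O)C1C[C@H]2[C@@H](CC=C3C(C)(C)CC[C@H](O)[C@]23C)C1=O | intermediate
15 | C13-allyl β-keto ester (allyl β, CO2t-Bu α) | CC(C)(C)OC(=O)[C@@]1(CC=C)C[C@H]2[C@@H](CC=C3C(C)(C)CC[C@H](O)[C@]23C)C1=O | intermediate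
16 | aldehyde (C13–CH2CHO) | CC(C)(C)OC(=O)[C@@]1(CC=O)C[C@H]2[C@@H](CC=C3C(C)(C)CC[C@H](O)[C@]23C)C1=O | intermediate
17 | dimethyl acetal of 16 | CC(C)(C)OC(=O)[C@@]1(CC(OC)OC)C[C@H]2[C@@H](CC=C3C(C)(C)CC[C@H](O)[C@]23C)C1=O | intermediate
18 | C1 trimethylsilyl ether of 17 | CC(C)(C)OC(=O)[C@@]1(CC(OC)OC)C[C@H]2[C@@H](CC=C3C(C)(C)CC[C@H](O[Si](C)(C)C)[C@]23C)C1=O | intermediate
19 | C1 trimethylsilyl ether of enol triflate 20 | CC(C)(C)OC(=O)[C@@]1(CC(OC)OC)C[C@H]2C(CC=C3C(C)(C)CC[C@H](O[Si](C)(C)C)[C@]23C)=C1OS(=O)(=O)C(F)(F)F | intermediate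
20 | enol triflate (C14(OTf)=C8; 1α-OH) | CC(C)(C)OC(=O)[C@@]1(CC(OC)OC)C[C@H]2C(CC=C3C(C)(C)CC[C@H](O)[C@]23C)=C1OS(=O)(=O)C(F)(F)F | intermediate
21 | unsaturated diester (C14(CO2Me)=C8) | COC(=O)C1=C2CC=C3C(C)(C)CC[C@H](O)[C@]3(C)[C@H]2C[C@]1(CC(OC)OC)C(=O)OC(C)(C)C | intermediate
22 | 14-epimer of 23 (14α-CO2Me) | COC(=O)[C@@H]1[C@@H]2CC=C3C(C)(C)CC[C@H](O)[C@]3(C)[C@H]2C[C@]1(CC(OC)OC)C(=O)OC(C)(C)C | intermediate
23 | saturated diester (8β-H, 9α-H, 14β-CO2Me, 13α-CO2t-Bu, 1α-OH) | COC(=O)[C@H]1[C@@H]2CC=C3C(C)(C)CC[C@H](O)[C@]3(C)[C@H]2C[C@]1(CC(OC)OC)C(=O)OC(C)(C)C | intermediate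
24 | 1α-acetate of 23 | COC(=O)[C@H]1[C@@H]2CC=C3C(C)(C)CC[C@H](OC(C)=O)[C@]3(C)[C@H]2C[C@]1(CC(OC)OC)C(=O)OC(C)(C)C | intermediate
25 | 7-oxo-5-ene (enone) | COC(=O)[C@H]1[C@@H]2C(=O)C=C3C(C)(C)CC[C@H](OC(C)=O)[C@]3(C)[C@H]2C[C@]1(CC(OC)OC)C(=O)OC(C)(C)C | intermediate
26 | 7β-alcohol | COC(=O)[C@H]1[C@@H]2[C@@H](O)C=C3C(C)(C)CC[C@H](OC(C)=O)[C@]3(C)[C@H]2C[C@]1(CC(OC)OC)C(=O)OC(C)(C)C | intermediate
27 | 1α,7β-diacetate | COC(=O)[C@H]1[C@@H]2[C@@H](OC(C)=O)C=C3C(C)(C)CC[C@H](OC(C)=O)[C@]3(C)[C@H]2C[C@]1(CC(OC)OC)C(=O)OC(C)(C)C | intermediate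
28 | 5α-hydroperoxide | COC(=O)[C@H]1[C@@H]2[C@@H](OC(C)=O)C[C@@]3(OO)C(C)(C)CC[C@H](OC(C)=O)[C@]3(C)[C@H]2C[C@]1(CC(OC)OC)C(=O)OC(C)(C)C | intermediate
29 | 5α-alcohol | COC(=O)[C@H]1[C@@H]2[C@@H](OC(C)=O)C[C@@]3(O)C(C)(C)CC[C@H](OC(C)=O)[C@]3(C)[C@H]2C[C@]1(CC(OC)OC)C(=O)OC(C)(C)C | intermediate
30 | aldehyde acid (C13–CO2H, C13–CH2CHO) | COC(=O)[C@H]1[C@@H]2[C@@H](OC(C)=O)C[C@@]3(O)C(C)(C)CC[C@H](OC(C)=O)[C@]3(C)[C@H]2C[C@]1(CC=O)C(=O)O | intermediate
31 | spiro hydroxy lactone (C16 lactol, both epimers) | COC(=O)[C@H]1[C@@H]2[C@@H](OC(C)=O)C[C@@]3(O)C(C)(C)CC[C@H](OC(C)=O)[C@]3(C)[C@H]2C[C@@]12CC(O)OC2=O | intermediate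
32 | lactol mesylate | COC(=O)[C@H]1[C@@H]2[C@@H](OC(C)=O)C[C@@]3(O)C(C)(C)CC[C@H](OC(C)=O)[C@]3(C)[C@H]2C[C@@]12CC(OS(C)(=O)=O)OC2=O | intermediate
33 | enol lactone (C15=C16) | COC(=O)[C@H]1[C@@H]2[C@@H](OC(C)=O)C[C@@]3(O)C(C)(C)CC[C@H](OC(C)=O)[C@]3(C)[C@H]2C[C@@]12C=COC2=O | intermediate
34 | bromohydrin (15-Br anti to C14, 16-OH syn to C14) | COC(=O)[C@H]1[C@@H]2[C@@H](OC(C)=O)C[C@@]3(O)C(C)(C)CC[C@H](OC(C)=O)[C@]3(C)[C@H]2C[C@@]12[C@H](Br)[C@@H](O)OC2=O | intermediate
35 | spirocaesalmin | COC(=O)[C@H]1[C@@H]2[C@@H](OC(C)=O)C[C@@]3(O)C(C)(C)CC[C@H](OC(C)=O)[C@]3(C)[C@H]2C[C@]12C(=O)O[C@@H]1O[C@@H]12 | target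

Total step count: 20. Longest linear sequence: 20 steps (from 1; dienophile 7 is purchased).

Steps most likely to fail

Step 4. The cycloaddition may be too slow at the fully substituted diene terminus that carries the inside methyl, so that thermal [1,5]-hydrogen shift of the diene or erosion of endo/exo control takes over. The fallback uses a sterically less demanding alkyne on a silicon tether and sets C9 afterwards. It sets out from 6: iPr2SiCl2 and imidazole, then methyl 4-hydroxybut-2-ynoate, should give the silylene acetal F1. Heating in toluene at 130 °C should give the cyclic silylene acetal F2 with a C8=C9 double bond and no endo/exo question. Bu4NF frees the diol, which lactonises to butenolide F3. Mg in MeOH reduces the butenolide with protonation at C9 anti to the C10 methyl to give the saturated lactone F4 (C8 epimers). The Claisen condensation of step 5 applied to F4, during which C8 equilibrates as the ketone enolate, comes back to the route at 11.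

Step 7. Facial selection at the planar enolate may be insufficient if the catalyst is mismatched with the substrate, giving the C13 epimer. The fallback replaces catalyst control by a covalently bound auxiliary. It sets out from 14: condensation with tert-butyl L-valinate should give the enamino ester F5. Deprotonation with LiN(i-Pr)2 and alkylation of the chelated lithio-enamine with allyl bromide, anti to the isopropyl group, should give the imine F6 (the D-valinate serves if the other face is needed). Hydrolysis with aqueous acetic acid comes back to the route at 15.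

Step 20. Bromonium formation on the enol lactone may show poor facial selectivity, or the configuration at C15 may be lost through the ring-opened bromo aldehyde before the epoxide closes. The fallback sets C15 by catalyst control on the open-chain form. It sets out from 31, whose ring-opened aldehyde tautomer should undergo enamine-catalysed α-chlorination (N-chlorosuccinimide, (2R,5R)-2,5-diphenylpyrrolidine, CH2Cl2, 0 °C) to the chloro lactol F7. Cs2CO3 in MeCN at 0 °C then closes the epoxide and comes back to the route at 35.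

Further compounds
F1 | step 4 | diisopropylsilylene acetal of 6 and methyl 4-hydroxybut-2-ynoate | COC(=O)C#CCO[Si](C(C)C)(C(C)C)O[C@H]1CCC(C)(C)C(C=C)=C1C
F2 | step 4 | cyclic silylene acetal cycloadduct (C5=C6 and C8=C9, C8–CO2Me) | COC(=O)C1=C2CO[Si](C(C)C)(C(C)C)O[C@H]3CCC(C)(C)C(=CC1)[C@@]23C
F3 | step 4 | butenolide (C14(=O)–O–C11H2 on C8=C9; 1α-OH; C5=C6) | O=C1OCC2=C1CC=C1C(C)(C)CC[C@H](O)[C@]21C
F4 | step 4 | saturated lactone (9α-H, C8 epimers) | O=C1OC[C@H]2C1CC=C1C(C)(C)CC[C@H](O)[C@]21C
F5 | step 7 | enamino ester of 14 with tert-butyl L-valinate | CC(C)(C)OC(=O)C1=C(N[C@@H](C(C)C)C(=O)OC(C)(C)C)[C@@H]2CC=C3C(C)(C)CC[C@H](O)[C@]3(C)[C@H]2C1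
F6 | step 7 | C13-allyl imine of 15 with tert-butyl L-valinate | CC(C)(C)OC(=O)[C@@]1(CC=C)C[C@H]2[C@@H](CC=C3C(C)(C)CC[C@H](O)[C@]23C)C1=N[C@@H](C(C)C)C(=O)OC(C)(C)C
F7 | step 20 | chloro lactol (15-Cl anti to C14, C16 lactol) | COC(=O)[C@H]1[C@@H]2[C@@H](OC(C)=O)C[C@@]3(O)C(C)(C)CC[C@H](OC(C)=O)[C@]3(C)[C@H]2C[C@@]12[C@H](Cl)C(O)OC2=O
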